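Its constants are made up.

If a reagent reaches the flask only as a gas, the reckoning begins with how much of it stands dissolved while the reaction draws on it, so here are the two flasks and their steps.

| setting | ochre | amber |
|---|---|---|
| electrophile | 20 mM | 20 mM |
| free base | 1.00 equiv | 1.30 equiv |
| gas | 1.1 mM (held) | 1.1 mM (held) |
| time | 30 min | 30 min |

    electrophile + nucleophile → acid set free + target (k1 = 0.21 L mol⁻¹ s⁻¹)
    nucleophile + acid set free ⇌ protonated nucleophile, settled at all times (K2 = 2.9 × 10⁶ L mol⁻¹)
    acid set free + free base ⇌ salt of the base, settled at all times (K3 = 91 L mol⁻¹)
    electrophile + target → side product (k4 = 0.010 L mol⁻¹ s⁻¹)
    gas ⇌ nucleophile, rate k5*(csat - [nucleophile]) (k5 = 0.019 s⁻¹, csat = 1.1 mM)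
    2 nucleophile → self-condensation product (k6 = 0.25 L mol⁻¹ s⁻¹)

- a species is counted by the electrophile in it: one side product counts as two
- a step written with two of one species runs at k times the square of its concentration and takes two of it each time
- at the start none of nucleophile is dissolved
- run time (ochre): 30 min

* part of the electrophile that has reacted at the end, ochre
* part of the electrophile that has reacted at the end, amber
* what raising the equivalents of free base from its lowest to its highest value here does to the part of the electrophile that has reacted (changes below 5 percentage points count as none) (no change / it falls / it rises)

Two of us dispute this by hand. My colleague holds that the gas keeps the liquid at saturation, 1.1 mM, so that the electrophile decays as a pseudo-first-order species and 34.0% has reacted after 30 min.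

I hold that the first step draws the level down, and at double cost, since each turn frees one acid and that acid takes a second nucleophile. The nucleophile's binding constant times saturation stands at 3190, against 1.8 for the free base at the start in ochre. So I define a draw ratio, two times the first step's constant times the electrophile charged, divided by the transfer coefficient, which is 0.442 in both flasks. With the electrophile held as charged, my reckoning puts the level at saturation where this ratio is small and at saturation divided by the ratio where it is large, and one form joins both ends: saturation divided by one plus the draw ratio, the fed level, here 0.763 mM.

Holding the nucleophile there, the first step alone gives 25.0% in ochre and 25.0% in amber, and I expect no change. The fourth step adds to my figure, though the target's half-life under it in ochre, with the electrophile as charged, 58 min, is longer than the run.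

The forecast takes my side of the dispute with a higher number, 28% in ochre and 28% in amber, each from 24% to 32%, and no change. It puts the nucleophile near 0.75 to 0.8 mM, counts the small side reaction in, and argues that “the acid sits on the nucleophile, the base stays almost idle”.

The simulation gives 28.3% in ochre and 28.3% in amber, no change between them, so the extra free base in amber is not the reason for the reacted part, and my colleague's figure stands too high. Part of the reason the reacted part stands there is the slowness of the gas passage, acting together with the time allowed: ochre gives 37.7% with that slowness struck out, the case where his saturated level belongs, and 99.5% left ten times as long. Ochre's nucleophile reads 0.784 mM at 15.0 min against the fed level of 0.763 mM. In the neighbour like amber but with 80 mM of electrophile, the fed level drops to 0.397 mM, which gives a first-step turnover of 13.9% against 14.3% read as target plus half the side product.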